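**Plan**

- Retrosynthesis: the sulfate O–S bond, the C7 O–CH3 bond and the two benzyl ethers are cut first. Ring A is then cut at C3a–C7a and C6–C7, which also opens ring B and leaves a 2,4-disubstituted furan on C3 and an ethynyl ether on the C2 oxygen.
- Further back: the O–C(sp) bond of the ynol ether, the furan C4–propyl bond, the C2–C3 bond (aldol) and the CH2–CO bond of a furylacetic acid (one-carbon homologation of 4-bromo-2-furaldehyde).
- Forward: homologation, acylation of the auxiliary, aldol (joins ring C and sets C2–C3), reduction, O-benzylation, attachment of the C5 chain, ynol ether formation. Rings B and A then arise together in one gold-catalysed operation, followed by O-methylation, desilylation, sulfation and debenzylation.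
- Enabling feature (numbering O1, C2, C3, C3a–C7a): ring A carries oxygen on C7a (O1) and on the adjacent C7, and C3a carries C3. This fused ortho-dioxygenated arene is exactly what a furan tethered to an ynol ether isomerises to.
- Stereochemistry: C2 and C3 both come from one Evans syn-aldol with (S)-4-benzyl-1,3-oxazolidin-2-one. The (2R,3S) adduct maps onto (2S,3R) in the target, and neither centre is touched afterwards.

Key step: step 9

Remark: the target is drawn as the free hydrogen sulfate; the sulfate is carried as its sodium salt 27 and protonated only in the last work-up. Compounds 1, 2, 6, 9, 16 and 19 are taken as purchased.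

**Step 1**
Reactants: 1 4-bromo-2-furaldehyde; 2 p-toluenesulfonylmethyl isocyanide (TosMIC)
Product: 4 (4-bromofuran-2-yl)acetonitrile, via tosylvinylformamide 3 (not isolated)
Conditions: t-BuOK (2.2 equiv), DME, −40 °C; then MeOH, reflux
Reagents that add atoms: none
Why: Van Leusen reductive cyanation, in which the TosMIC anion adds to the aldehyde, the oxazoline adduct opens to the 1-tosylvinylformamide 3, and methanolysis of the formyl group with loss of sulfinate should leave the one-carbon-homologated nitrile, the ring bromide being inert to the base at low temperature.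

**Step 2**
Reactants: 4 (4-bromofuran-2-yl)acetonitrile
Product: 5 (4-bromofuran-2-yl)acetic acid
Conditions: NaOH (4 M aq), EtOH, reflux; then HCl (aq) to pH 3, 0 °C
Reagents that add atoms: sodium hydroxide, [Na+].[OH-]; water, O
Why: Alkaline nitrile hydrolysis to the carboxylate, chosen because furans tolerate hot base but not hot acid, and cold acidification should release the arylacetic acid without decarboxylation.

**Step 3**
Reactants: 5 (4-bromofuran-2-yl)acetic acid; 6 (S)-4-benzyl-1,3-oxazolidin-2-one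
Product: 8 (S)-4-benzyl-3-[(4-bromofuran-2-yl)acetyl]-1,3-oxazolidin-2-one, via pivalic mixed anhydride 7 (not isolated)
Conditions: PivCl, Et3N, THF, −20 °C; then LiCl, 6, −20 °C to rt
Reagents that add atoms: none
Why: N-acylation of the oxazolidinone through a mixed pivalic anhydride under LiCl/Et3N activation, a standard imide synthesis that avoids the ketene formation an arylacetyl chloride would risk.

**Step 4**
Reactants: 8 (S)-4-benzyl-3-[(4-bromofuran-2-yl)acetyl]-1,3-oxazolidin-2-one; 9 4-benzyloxy-3-methoxybenzaldehyde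
Product: 12 (4S)-4-benzyl-3-[(2R,3S)-3-(4-benzyloxy-3-methoxyphenyl)-2-(4-bromofuran-2-yl)-3-hydroxypropanoyl]-1,3-oxazolidin-2-one, via Z-boron enolate 10 (not isolated), via boron aldolate 11 (not isolated)
Conditions: Bu2BOTf, i-Pr2NEt, CH2Cl2, −78 to 0 °C; 9, −78 to 0 °C; then pH 7 buffer, MeOH, 30% H2O2, 0 °C
Reagents that add atoms: none
Why: Evans boron syn-aldol, in which soft enolisation gives the Z-enolate 10 and the aldehyde adds through a closed Zimmerman–Traxler chair on the enolate face away from the 4-benzyl group, so that both stereocentres (later C3 and C2) are set as the (2R,3S) syn adduct.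

**Step 5**
Reactants: 12 syn-aldol imide
Product: 13 (1S,2R)-1-(4-benzyloxy-3-methoxyphenyl)-2-(4-bromofuran-2-yl)propane-1,3-diol
Conditions: LiBH4, MeOH (2 equiv), THF, 0 °C
Reagents that add atoms: none
Why: Reductive cleavage of the N-acyl oxazolidinone by borohydride at the activated exocyclic carbonyl, which should give the primary alcohol without touching the aryl bromide or benzyl ether and removes the acidity of the furyl-bearing centre.

**Step 6**
Reactants: 13 (1S,2R)-1,3-diol
Product: 15 (1S,2R)-3-benzyloxy-1-(4-benzyloxy-3-methoxyphenyl)-2-(4-bromofuran-2-yl)propan-1-ol, via stannylene acetal 14 (not isolated)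
Conditions: Bu2SnO, toluene, reflux (Dean–Stark); then BnBr, Bu4NI, 90 °C
Reagents that add atoms: benzyl bromide, BrCc1ccccc1
Why: Stannylene-acetal-directed regioselective O-alkylation, in which the six-membered dibutylstannylene activates the less hindered primary oxygen so that it should be benzylated in preference to the secondary benzylic one.

**Step 7**
Reactants: 15 (1S,2R)-3-benzyloxy-1-(4-benzyloxy-3-methoxyphenyl)-2-(4-bromofuran-2-yl)propan-1-ol; 16 allyloxy(tert-butyl)dimethylsilane
Product: 18 (1S,2R)-3-benzyloxy-1-(4-benzyloxy-3-methoxyphenyl)-2-{4-[3-(tert-butyldimethylsilyloxy)propyl]furan-2-yl}propan-1-ol, via B-alkyl-9-BBN 17 (not isolated)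
Conditions: 16, 9-BBN, THF, rt; then 15, PdCl2(dppf) (5 mol%), K3PO4 (3 M aq), DMF/THF, 60 °C
Reagents that add atoms: none
Why: B-alkyl Suzuki–Miyaura coupling, in which anti-Markovnikov hydroboration of 16 gives the primary alkylborane 17 that transmetallates under base to the furylpalladium species formed by oxidative addition of zerovalent palladium into the C–Br bond, the free hydroxyl and the ethers being tolerated.

**Step 8**
Reactants: 18 (1S,2R)-furyl alcohol; 19 trichloroethylene
Product: 22 1-benzyloxy-4-[(1S,2R)-3-benzyloxy-1-ethynyloxy-2-{4-[3-(tert-butyldimethylsilyloxy)propyl]furan-2-yl}propyl]-2-methoxybenzene, via dichlorovinyl ether 20 (not isolated), via lithium alkynyl ether 21 (not isolated)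
Conditions: KH, THF, 0 °C to rt; 19, −50 °C to rt; then n-BuLi (2.5 equiv), −78 to −40 °C; MeOH, −78 °C; cold work-up, used at once
Reagents that add atoms: none
Why: Trichloroethylene-based ynol ether synthesis, in which the potassium alkoxide adds to dichloroacetylene formed in situ to give the (E)-1,2-dichlorovinyl ether 20 and n-BuLi effects dehydrochlorination and chlorine–lithium exchange to acetylide 21, protonated by MeOH, the carbinol C–O bond and hence the configuration staying intact.

**Step 9**
Reactants: 22 (1S,2R)-ethynyl ether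
Product: 24 (2S,3R)-2-(4-benzyloxy-3-methoxyphenyl)-3-(benzyloxymethyl)-5-[3-(tert-butyldimethylsilyloxy)propyl]-2,3-dihydro-1-benzofuran-7-ol, via arene oxide 23 (not isolated)
Conditions: Ph3PAuNTf2 (5 mol%), CH2Cl2, 4 Å MS, 0 °C to rt
Reagents that add atoms: none
Why: Ph3PAuNTf2 (monovalent gold) activates the ynol ether of 22, furan C2 adds to the oxygen-bearing alkyne carbon, and the resulting cyclopropyl gold carbenoid opens the furan to a dienal gold carbene whose carbonyl oxygen closes onto the carbene carbon to give an oxepine, which tautomerises to arene oxide 23 and opens to phenol 24 with release of the catalyst. The closest known reaction type is the gold-catalysed intramolecular furan–yne phenol synthesis, including its ynol ether and ynamide variants that give 7-hydroxy-2,3-dihydrobenzofurans and 7-hydroxyindolines. Ring B closes by 5-exo-dig attack of the furan on the alkyne (bond C3a–C7a), and ring A closes by 6π electrocyclisation of the oxepine to the arene oxide (bond C6–C7). No stereocentre is formed; C2 and C3 from step 4 are spectators. The step needs the furan to react in preference to electron-rich ring C and the hydroxyl to end on C7: the 2,4-dialkylfuran is the far stronger π-nucleophile and reaches the alkyne through a five-membered transition state, the polarised ynol ether directs attack to its oxygen-bearing carbon, and O1 on C7a stabilises the cation formed when the C6–O bond of the epoxide breaks. Dry conditions at or below room temperature should keep the benzylic ynol ether from hydration and from thermal sigmatropic rearrangement.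

**Step 10**
Reactants: 24 (2S,3R)-dihydrobenzofuran-7-ol
Product: 25 tert-butyl{3-[(2S,3R)-2-(4-benzyloxy-3-methoxyphenyl)-3-(benzyloxymethyl)-7-methoxy-2,3-dihydro-1-benzofuran-5-yl]propoxy}dimethylsilane
Conditions: MeI, K2CO3, acetone, 40 °C
Reagents that add atoms: iodomethane, CI
Why: Williamson O-methylation of the only acidic hydroxyl, the C7 phenol, under carbonate conditions that leave silyl and benzyl ethers alone.

**Step 11**
Reactants: 25 7-methyl ether
Product: 26 3-[(2S,3R)-2-(4-benzyloxy-3-methoxyphenyl)-3-(benzyloxymethyl)-7-methoxy-2,3-dihydro-1-benzofuran-5-yl]propan-1-ol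
Conditions: Bu4NF, THF, 0 °C to rt
Reagents that add atoms: none
Why: Fluoride-mediated cleavage of the primary silyl ether, driven by Si–F bond formation, which should expose the chain hydroxyl alone because both other oxygens are benzylated.

**Step 12**
Reactants: 26 chain alcohol
Product: 27 sodium 3-[(2S,3R)-2-(4-benzyloxy-3-methoxyphenyl)-3-(benzyloxymethyl)-7-methoxy-2,3-dihydro-1-benzofuran-5-yl]propyl sulfate
Conditions: SO3·pyridine, pyridine, rt; then NaHCO3 (aq)
Reagents that add atoms: sulfur trioxide–pyridine complex, O=S(=O)([O-])[n+]1ccccc1; sodium hydrogen carbonate, [Na+].OC([O-])=O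
Why: O-sulfation of a primary alcohol with the sulfur trioxide–pyridine complex, regiochemistry being fixed because 26 has a single free hydroxyl, and neutralisation gives the stable sodium salt.

**Step 13**
Reactants: 27 sodium sulfate
Product: 28 3-[(2S,3R)-2-(4-hydroxy-3-methoxyphenyl)-3-(hydroxymethyl)-7-methoxy-2,3-dihydro-1-benzofuran-5-yl]propyl hydrogen sulfate
Conditions: H2 (1 atm), Pd/C (10% Pd), MeOH, rt; filter; HCl (1.0 equiv, aq), 0 °C; C18 desalting
Reagents that add atoms: none
Why: Catalytic hydrogenolysis of the aryl and the alkyl benzyl ether over palladium under neutral conditions, which the sulfate monoester anion and the ring B ether should survive at 1 atm, followed by protonation with one equivalent of acid to the hydrogen sulfate.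

**Compound list**

1 | 4-bromo-2-furaldehyde | O=Cc1cc(Br)co1 | starting material
2 | p-toluenesulfonylmethyl isocyanide (TosMIC) | [C-]#[N+]CS(=O)(=O)c1ccc(C)cc1 | starting material
3 | N-[2-(4-bromofuran-2-yl)-1-tosylethenyl]formamide | O=CNC(=Cc1cc(Br)co1)S(=O)(=O)c1ccc(C)cc1 | intermediate (not isolated)
4 | (4-bromofuran-2-yl)acetonitrile | N#CCc1cc(Br)co1 | intermediate
5 | (4-bromofuran-2-yl)acetic acid | OC(=O)Cc1cc(Br)co1 | intermediate
6 | (S)-4-benzyl-1,3-oxazolidin-2-one | O=C1N[C@@H](Cc2ccccc2)CO1 | starting material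
7 | (4-bromofuran-2-yl)acetic pivalic anhydride | CC(C)(C)C(=O)OC(=O)Cc1cc(Br)co1 | intermediate (not isolated)
8 | (S)-4-benzyl-3-[(4-bromofuran-2-yl)acetyl]-1,3-oxazolidin-2-one | O=C(Cc1cc(Br)co1)N1[C@@H](Cc2ccccc2)COC1=O | intermediate
9 | 4-benzyloxy-3-methoxybenzaldehyde (O-benzylvanillin) | COc1cc(C=O)ccc1OCc1ccccc1 | starting material
10 | (Z)-dibutylboron enolate of 8 | CCCCB(CCCC)O/C(=C\c1cc(Br)co1)N1[C@@H](Cc2ccccc2)COC1=O | intermediate (not isolated)
11 | O-dibutylboryl aldolate of 12 | COc1cc([C@@H](OB(CCCC)CCCC)[C@@H](C(=O)N2[C@@H](Cc3ccccc3)COC2=O)c2cc(Br)co2)ccc1OCc1ccccc1 | intermediate (not isolated)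
12 | (4S)-4-benzyl-3-[(2R,3S)-3-(4-benzyloxy-3-methoxyphenyl)-2-(4-bromofuran-2-yl)-3-hydroxypropanoyl]-1,3-oxazolidin-2-one | COc1cc([C@@H](O)[C@@H](C(=O)N2[C@@H](Cc3ccccc3)COC2=O)c2cc(Br)co2)ccc1OCc1ccccc1 | intermediate
13 | (1S,2R)-1-(4-benzyloxy-3-methoxyphenyl)-2-(4-bromofuran-2-yl)propane-1,3-diol | COc1cc([C@@H](O)[C@@H](CO)c2cc(Br)co2)ccc1OCc1ccccc1 | intermediate
14 | 2,2-dibutyl-1,3,2-dioxastannane (dibutylstannylene acetal) of diol 13 | COc1cc([C@H]2O[Sn](CCCC)(CCCC)OC[C@H]2c2cc(Br)co2)ccc1OCc1ccccc1 | intermediate (not isolated)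
15 | (1S,2R)-3-benzyloxy-1-(4-benzyloxy-3-methoxyphenyl)-2-(4-bromofuran-2-yl)propan-1-ol | COc1cc([C@@H](O)[C@@H](COCc2ccccc2)c2cc(Br)co2)ccc1OCc1ccccc1 | intermediate
16 | allyloxy(tert-butyl)dimethylsilane | C=CCO[Si](C)(C)C(C)(C)C | starting material
17 | 9-[3-(tert-butyldimethylsilyloxy)propyl]-9-borabicyclo[3.3.1]nonane | CC(C)(C)[Si](C)(C)OCCCB1C2CCCC1CCC2 | intermediate (not isolated)
18 | (1S,2R)-3-benzyloxy-1-(4-benzyloxy-3-methoxyphenyl)-2-{4-[3-(tert-butyldimethylsilyloxy)propyl]furan-2-yl}propan-1-ol | COc1cc([C@@H](O)[C@@H](COCc2ccccc2)c2cc(CCCO[Si](C)(C)C(C)(C)C)co2)ccc1OCc1ccccc1 | intermediate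
19 | trichloroethylene | ClC=C(Cl)Cl | starting material
20 | (E)-1,2-dichlorovinyl ether of 18 | COc1cc([C@@H](O/C(Cl)=C\Cl)[C@@H](COCc2ccccc2)c2cc(CCCO[Si](C)(C)C(C)(C)C)co2)ccc1OCc1ccccc1 | intermediate (not isolated)
21 | lithium acetylide of ynol ether 22 | COc1cc([C@@H](OC#C[Li])[C@@H](COCc2ccccc2)c2cc(CCCO[Si](C)(C)C(C)(C)C)co2)ccc1OCc1ccccc1 | intermediate (not isolated)
22 | 1-benzyloxy-4-[(1S,2R)-3-benzyloxy-1-ethynyloxy-2-{4-[3-(tert-butyldimethylsilyloxy)propyl]furan-2-yl}propyl]-2-methoxybenzene | COc1cc([C@@H](OC#C)[C@@H](COCc2ccccc2)c2cc(CCCO[Si](C)(C)C(C)(C)C)co2)ccc1OCc1ccccc1 | intermediate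
23 | 6,7-epoxy-6,7-dihydro form (arene oxide) of 24, (2S,3R), epoxide face not defined | COc1cc([C@H]2OC3=C([C@@H]2COCc2ccccc2)C=C(CCCO[Si](C)(C)C(C)(C)C)C2OC23)ccc1OCc1ccccc1 | intermediate (not isolated)
24 | (2S,3R)-2-(4-benzyloxy-3-methoxyphenyl)-3-(benzyloxymethyl)-5-[3-(tert-butyldimethylsilyloxy)propyl]-2,3-dihydro-1-benzofuran-7-ol | COc1cc([C@H]2Oc3c(O)cc(CCCO[Si](C)(C)C(C)(C)C)cc3[C@@H]2COCc2ccccc2)ccc1OCc1ccccc1 | intermediate
25 | tert-butyl{3-[(2S,3R)-2-(4-benzyloxy-3-methoxyphenyl)-3-(benzyloxymethyl)-7-methoxy-2,3-dihydro-1-benzofuran-5-yl]propoxy}dimethylsilane | COc1cc([C@H]2Oc3c(OC)cc(CCCO[Si](C)(C)C(C)(C)C)cc3[C@@H]2COCc2ccccc2)ccc1OCc1ccccc1 | intermediate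
26 | 3-[(2S,3R)-2-(4-benzyloxy-3-methoxyphenyl)-3-(benzyloxymethyl)-7-methoxy-2,3-dihydro-1-benzofuran-5-yl]propan-1-ol | COc1cc([C@H]2Oc3c(OC)cc(CCCO)cc3[C@@H]2COCc2ccccc2)ccc1OCc1ccccc1 | intermediate
27 | sodium 3-[(2S,3R)-2-(4-benzyloxy-3-methoxyphenyl)-3-(benzyloxymethyl)-7-methoxy-2,3-dihydro-1-benzofuran-5-yl]propyl sulfate | COc1cc([C@H]2Oc3c(OC)cc(CCCOS(=O)(=O)[O-])cc3[C@@H]2COCc2ccccc2)ccc1OCc1ccccc1.[Na+] | intermediate
28 | 3-[(2S,3R)-2-(4-hydroxy-3-methoxyphenyl)-3-(hydroxymethyl)-7-methoxy-2,3-dihydro-1-benzofuran-5-yl]propyl hydrogen sulfate | COc1cc([C@H]2Oc3c(OC)cc(CCCOS(=O)(=O)O)cc3[C@@H]2CO)ccc1O | target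

**Step count**

Total: 13 steps. Longest linear sequence: 13 steps (1 to 28); all other components are purchased.

**Steps most likely to fail**

Step 8. The hindered secondary potassium alkoxide may add only partly to the dichloroacetylene generated in situ, and the benzylic ynol ether may be lost through sigmatropic rearrangement or retro-ene fragmentation during work-up. The fallback builds the alkyne from the carbinol oxygen by olefination of a formate instead of addition to a chloroalkyne; it sets out from 18 and returns at 22. Formylation of 18 (formic acetic anhydride, pyridine) would give the formate ester F1. Corey–Fuchs-type dibromo-olefination of the formyl group (PPh3, CBr4, CH2Cl2) would give the 2,2-dibromovinyl ether F2. n-BuLi (2.2 equiv, THF, −78 °C) followed by MeOH would then give 22, which would be taken on cold without storage.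

Step 9. The gold-activated ynol ether may be captured by ring C or by traces of water, or the benzylic ynol ether may rearrange, before the furan adds; the arene oxide may also open toward C6. The fallback gives up the furan and the gold step: ring A is brought in intact and ring B is closed last by forming the C2–O1 bond under acid. It sets out from 9 and 6 and returns at 25.
- Purchased 5-bromo-2-hydroxy-3-methoxybenzaldehyde F3 would be protected (MOMCl, i-Pr2NEt) as the MOM ether aldehyde F4.
- F4 would be homologated with 2 as in step 1 to the arylacetonitrile F5 and hydrolysed (NaOH; citric acid) to the arylacetic acid F6.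
- F6 would be joined to 6 (PivCl, Et3N, LiCl) as the arylacetyl imide F7.
- The Bu2BOTf/i-Pr2NEt syn-aldol with 9 should give the syn-aldol imide F8, and LiBH4 the (1S,2R)-diol F9.
- HCl in MeOH/THF would remove the MOM group and close ring B through the para-benzyloxybenzyl cation to the bromo-dihydrobenzofuran methanol F10, with the trans ring expected as the kinetic and thermodynamic product and C3 untouched.
- NaH/BnBr would give the benzyl ether F11, and B-alkyl Suzuki coupling of F11 with 17 (from 16 as in step 7) would give 25.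

Step 13. Cleavage of the alkyl benzyl ether may stall on the anionic sulfate salt (catalyst inhibition by residual pyridine), and forcing conditions could then erode the benzylic C2–O1 bond of ring B or the sulfate. The fallback changes the protecting-group plan so that the last step is a basic deacylation; it sets out from 25 and returns at 28.
- Hydrogenolysis at the neutral stage 25 (H2, Pd/C, EtOAc/MeOH) would give the phenol alcohol F12.
- Ac2O/pyridine would give the diacetate F13, and HF·pyridine in THF the chain alcohol diacetate F14.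
- SO3·pyridine followed by NaHCO3 would give the sulfated diacetate sodium salt F15.
- K2CO3 in MeOH at 0 °C followed by HCl (1.0 equiv) would give 28.

**Further compounds**

F1 | step 8 | (1S,2R)-3-benzyloxy-1-(4-benzyloxy-3-methoxyphenyl)-2-{4-[3-(tert-butyldimethylsilyloxy)propyl]furan-2-yl}propyl formate | COc1cc([C@@H](OC=O)[C@@H](COCc2ccccc2)c2cc(CCCO[Si](C)(C)C(C)(C)C)co2)ccc1OCc1ccccc1
F2 | step 8 | 1-benzyloxy-4-[(1S,2R)-3-benzyloxy-1-(2,2-dibromoethenyloxy)-2-{4-[3-(tert-butyldimethylsilyloxy)propyl]furan-2-yl}propyl]-2-methoxybenzene | COc1cc([C@@H](OC=C(Br)Br)[C@@H](COCc2ccccc2)c2cc(CCCO[Si](C)(C)C(C)(C)C)co2)ccc1OCc1ccccc1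
F3 | step 9 | 5-bromo-2-hydroxy-3-methoxybenzaldehyde (purchased) | COc1cc(Br)cc(C=O)c1O
F4 | step 9 | 5-bromo-3-methoxy-2-(methoxymethoxy)benzaldehyde | COCOc1c(OC)cc(Br)cc1C=O
F5 | step 9 | [5-bromo-3-methoxy-2-(methoxymethoxy)phenyl]acetonitrile | COCOc1c(OC)cc(Br)cc1CC#N
F6 | step 9 | [5-bromo-3-methoxy-2-(methoxymethoxy)phenyl]acetic acid | COCOc1c(OC)cc(Br)cc1CC(=O)O
F7 | step 9 | (S)-4-benzyl-3-{[5-bromo-3-methoxy-2-(methoxymethoxy)phenyl]acetyl}-1,3-oxazolidin-2-one | COCOc1c(OC)cc(Br)cc1CC(=O)N1[C@@H](Cc2ccccc2)COC1=O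
F8 | step 9 | (4S)-4-benzyl-3-{(2S,3S)-3-(4-benzyloxy-3-methoxyphenyl)-2-[5-bromo-3-methoxy-2-(methoxymethoxy)phenyl]-3-hydroxypropanoyl}-1,3-oxazolidin-2-one | COc1cc([C@@H](O)[C@@H](C(=O)N2[C@@H](Cc3ccccc3)COC2=O)c2cc(Br)cc(OC)c2OCOC)ccc1OCc1ccccc1
F9 | step 9 | (1S,2R)-1-(4-benzyloxy-3-methoxyphenyl)-2-[5-bromo-3-methoxy-2-(methoxymethoxy)phenyl]propane-1,3-diol | COc1cc([C@@H](O)[C@@H](CO)c2cc(Br)cc(OC)c2OCOC)ccc1OCc1ccccc1
F10 | step 9 | [(2S,3R)-2-(4-benzyloxy-3-methoxyphenyl)-5-bromo-7-methoxy-2,3-dihydro-1-benzofuran-3-yl]methanol | COc1cc([C@H]2Oc3c(OC)cc(Br)cc3[C@@H]2CO)ccc1OCc1ccccc1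
F11 | step 9 | (2S,3R)-2-(4-benzyloxy-3-methoxyphenyl)-3-(benzyloxymethyl)-5-bromo-7-methoxy-2,3-dihydro-1-benzofuran | COc1cc([C@H]2Oc3c(OC)cc(Br)cc3[C@@H]2COCc2ccccc2)ccc1OCc1ccccc1
F12 | step 13 | 4-{(2S,3R)-5-[3-(tert-butyldimethylsilyloxy)propyl]-3-(hydroxymethyl)-7-methoxy-2,3-dihydro-1-benzofuran-2-yl}-2-methoxyphenol | COc1cc([C@H]2Oc3c(OC)cc(CCCO[Si](C)(C)C(C)(C)C)cc3[C@@H]2CO)ccc1O
F13 | step 13 | {(2S,3R)-2-(4-acetoxy-3-methoxyphenyl)-5-[3-(tert-butyldimethylsilyloxy)propyl]-7-methoxy-2,3-dihydro-1-benzofuran-3-yl}methyl acetate | COc1cc([C@H]2Oc3c(OC)cc(CCCO[Si](C)(C)C(C)(C)C)cc3[C@@H]2COC(C)=O)ccc1OC(C)=O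
F14 | step 13 | [(2S,3R)-2-(4-acetoxy-3-methoxyphenyl)-5-(3-hydroxypropyl)-7-methoxy-2,3-dihydro-1-benzofuran-3-yl]methyl acetate | COc1cc([C@H]2Oc3c(OC)cc(CCCO)cc3[C@@H]2COC(C)=O)ccc1OC(C)=O
F15 | step 13 | sodium 3-[(2S,3R)-3-(acetoxymethyl)-2-(4-acetoxy-3-methoxyphenyl)-7-methoxy-2,3-dihydro-1-benzofuran-5-yl]propyl sulfate | COc1cc([C@H]2Oc3c(OC)cc(CCCOS(=O)(=O)[O-])cc3[C@@H]2COC(C)=O)ccc1OC(C)=O.[Na+]
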